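## The problem

The target is an azaphilone, a 6H-isochromene-6,8(7H)-dione in which the pyran ring A (O2, C1, C3, C4, C4a, C8a) is fused through the C4a–C8a bond to the carbocyclic ring B (C4a, C5, C6, C7, C8, C8a). The three ring double bonds (C3=C4, C4a=C5, C8a=C1) and the two ketones form one cross-conjugated vinylogous ester. It is electrophilic at C1 and does not survive amines, strong base, hydride or hydrogenation, so the fully unsaturated core should appear late. There is a single stereocentre, the quaternary C7 (S), which carries a methyl group and an acyloxy oxygen between the C6 and C8 ketones. No second centre exists that could direct it, so a reagent or catalyst has to set it; once set it cannot epimerise by enolisation, but it could be lost by a retro-benzoin or α-ketol shift. The C7 oxygen is esterified with orsellinic acid, whose carboxyl group is flanked by a methyl and a hydroxyl group. A tertiary alcohol therefore has to be joined to a doubly ortho-substituted acyl group, and two phenols have to be freed at the end under conditions the core tolerates. The C3 side chain is an (E)-allylic acetate in conjugation with the ring A enol ether; it excludes zerovalent palladium, basic methanolysis and strongly ionising acid. The feature that opens the route is that C7 is a tertiary carbinol carbon bonded directly to the C8 ketone on C8a: the C7–C8 bond is the one an acyl anion at C8 would make with a methyl ketone at C7. This holds only if ring B is carried at the 4a,5-dihydro level (sp3 C4a, so the ketol cannot tautomerise to an arene) and C6 is masked as a ketal; the C4a=C5 bond and the C6 ketone must then be restored afterwards.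

## Retrosynthesis

**Silyl ethers and the ester bond.** The target 23 is traced to its bis(tert-butyldimethylsilyl) ether 22. Compound 22 is cut at the C7 O–acyl bond into the azaphilone alcohol 18 and the acid chloride 21, which comes from orsellinic acid 19 through the tris-silyl compound 20. Cutting here keeps the hindered ester and its silyl ethers away from the carbene, base and carbenium chemistry of ring construction. The cut is placed at 18 and not at the earlier ketol 15 because in 18 the carbinol carbon is flanked by two planar carbonyl carbons, whereas in 15 one neighbour is a quaternary ketal carbon. The precursors are a two-step acylating agent and a bicyclic alcohol with one stereocentre. The forward reaction must acylate a tertiary hydroxyl with a doubly ortho-substituted aroyl chloride without base damage to the core, and the final fluoride must spare the allylic acetate.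

**C4a=C5 and the C6 carbonyl.** 18 is traced to the 4a,5-dihydro ketal 15 by adding two hydrogens across C4a=C5 and re-masking C6 as its dimethyl ketal. In the forward sense a carbenium ion takes hydride from C4a to give the pyrylium salt 16, loss of a C5 proton gives the 4-alkylidenepyran 17, and dilute acid frees the ketone. The neighbouring order, ketal hydrolysis first and dehydrogenation second, is rejected: in 15 the ketal sits beside the carbinol carbon and its oxocarbenium ion is destabilised, whereas in 17 it is a vinylogous orthoester that ionises with the help of O2. No atoms are saved, but the electrophilic trienedione is exchanged for a compound with an sp3 C4a. The forward reaction asks that C4a–H, doubly allylic and leading to an aromatic cation, be a better hydride donor than the allylic CH2OAc group.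

**C7–C8, the key cut.** 15 is cut between C7 and C8 to the pyran aldehyde 14. The neighbouring cuts are less useful. C8–C8a or C5–C6 would be acylations that need the C7 centre ready-made in an acyclic acyl donor. C4a–C8a would be an arene-forming aldol that leaves C7 to a later oxidative dearomatisation. Only the C7–C8 cut closes ring B and creates C7 under catalyst control in the same event. 14 has one ring fewer and no stereocentre that matters, since its C4a centre is racemic and later flattened. The forward reaction asks a chiral carbene to turn the vinylogous formyl group into an acyl-anion equivalent, close a six-membered ring onto the ketone and choose the ketone face whatever the configuration at C4a.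

**Ring A.** 14 is a 4H-pyran, the cyclodehydrated form of a 1,5-dicarbonyl compound. Cuts at C4a–C8a (a Knoevenagel double bond in the forward sense), C4–C4a and O2–C3 give three pieces: aldehyde 5 (C4a with the C5–C7 arm), sodium malondialdehyde 11 (C1, C8a, C8) and the silyl dienol ether 9 (C3, C4 and the side chain). They are joined through the alkylidene malondialdehyde 12 and the silyl ketal 13. The alternative Michael addition of 11 to a cross-conjugated dienone would have to choose between two similar β-carbons, and a late cross-coupling of the side chain would bring zerovalent palladium to an allylic acetate. The chosen cut builds ring A in one operation from pieces of three to seven carbons with the acetate in place. It asks that 9 react through its enol ether double bond and not as a diene, and that the β-ketal of 5 and 12 not lose methanol.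

**The arm.** 5 comes from the alkene 4 by oxidative cleavage, 4 from the ester 3 by exchange of methoxide for methyl, and 3 from methyl dimethoxyacetate 1 and allyl bromide 2 by forming the C5–C6 bond. The ketal is thus present from the first step and never has to be installed on a 1,2-diketone, where regiochemistry would be open. The forward reactions are an enolate alkylation, a Grignard addition that must stop at the ketone, and an ozonolysis.

**Side chain and C3 unit.** 9 comes from the enone 8 by enol silylation, and 8 from but-3-en-2-one 6 and the diacetate 7 by cross-metathesis across the side-chain double bond, which sets the E geometry and carries the acetate from the start. 11 is the hydrolysis product of 1,1,3,3-tetramethoxypropane 10.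

## Roads not taken

**Alternative 1:** The cut is the C4a–C8a bond of an aromatic ring B. In the forward direction hydroxide opens the 4-pyranone A2 to a polyketo ester enolate, the β-keto ester carbon (C8a) adds to the C4a ketone, and dehydration and enolisation give the resorcylate A1, in which C1 is a tert-butyl ester. From A1 the ester would be taken to the aldehyde, the ketone closed onto it, and C7 hydroxylated by oxidative dearomatisation before esterification.
- Merits: the arene intermediates are robust, the whole carbon skeleton is present early, and the passage from an ortho-formylbenzyl ketone to an azaphilone is the best-precedented entry to this class.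
- Weak points: hydroxide meets a γ-silyloxy enone that can add or eliminate. The polyketo chain has several methylene and ketone partners, so isomeric arenes or pyranones can form. The ester must be reduced beside an enone. The silyl ether must be exchanged for the acetate. C7 would be set by an oxidative dearomatisation that needs either a stoichiometric chiral oxidant or a racemic oxidant and a resolution.
- Comparison: this road is better in the stability of its intermediates, and its late steps rest on firmer ground than the hydride abstraction of the chosen plan. The chosen plan sets against it a catalytic, organocatalytic creation of C7, no redox correction at C1 and no protecting-group exchange on the side chain.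

**Alternative 2:** The cut takes the C4a–C4 and C8a–C1 bonds at once. Fluoride would generate the benzyne A4, the enolate of the β-keto aldehyde A5 would add through carbon at C4a, the aryl anion at C8a would attack the formyl group, and fragmentation of the four-membered alkoxide would give the ortho-formylbenzyl ketone A3.
- Merits: two bonds form in one step, A3 has exactly the oxidation level needed for cyclisation, and addition to an alkoxy-substituted aryne should place the carbon nucleophile remote from the flanking oxygen, which is the required regiochemistry.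
- Weak points: aryne acyl-alkylation is established mainly for β-keto esters, and here a formyl group would have to migrate. A5 is an enolised keto aldehyde with an enone and an allylic acetate, fragile towards fluoride and base. The aryne precursor needs a multi-step synthesis. The methoxymethyl ethers must be removed with acid beside the allylic acetate. C7 is again left to an oxidative dearomatisation.
- Comparison: this road would reach the bicyclic skeleton in fewer steps than the chosen plan, but it shares the stereochemical problem of Alternative 1. The chosen plan answers that problem with a catalytic step.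

**Alternative 3:** The cuts are C5–C6 and C8–C8a. The exocyclic carbon of the 4-methylenepyran A7 would attack the acid chloride of the enantiopure malonyl derivative A8. Trifluoroacetic acid and its anhydride would then unmask and activate the tert-butyl ester so that C8a is acylated, giving A6, which is the same compound as 22.
- Merits: this is the most convergent plan. The stereocentre and the hindered ester are made in a small fragment, no dehydrogenation and no late esterification are needed, and A6 is one step from the target.
- Weak points: A7 is a very electron-rich enol ether that is readily protonated to a pyrylium ion and polymerises. After the first acylation the pyran is a vinylogous ester, so C8a is a poor nucleophile and its acylation by a mixed anhydride has no close precedent. The configuration of A8 rests only on the difference between its two carboxyl groups, so any acyl exchange under the acidic activation would erode it. The aroyl group and the silyl ethers must survive trifluoroacetic acid, and A8 needs an asymmetric synthesis of its own.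
- Comparison: if the annulation worked, this road would be shorter and would avoid the two weakest steps of the chosen plan, the hydride abstraction and the hindered acylation. The chosen plan sets against it a ring closure of a known catalytic asymmetric type and a stereocentre that is created, not carried through an activation that can scramble it.

Key step: step 8

Assumption: the (5aS,10bR) antipode of the triazolium salt is taken to deliver (7R)-15; should the opposite sense be found, the (5aR,10bS) salt is used and nothing else changes.
Remark: compounds 14 and 15 are carried as mixtures at C4a, which becomes planar in step 9.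

## Route

Step 1
Reactants: 1 methyl 2,2-dimethoxyacetate; 2 allyl bromide
Product: 3 methyl 2,2-dimethoxypent-4-enoate
Conditions: LiN(iPr)2, THF, −78 °C; then 2, DMPU, −78 to −20 °C
Reagents that add atoms: none
Why: Ester enolate alkylation: the amide base removes the acetal C–H of 1, and the doubly oxygenated enolate, a known glyoxylate anion equivalent, is alkylated by the reactive allylic bromide to put C5 and the ketal carbon C6 in place.

Step 2
Reactants: 3 methyl 2,2-dimethoxypent-4-enoate
Product: 4 3,3-dimethoxyhex-5-en-2-one
Conditions: MeMgBr (1.1 equiv), THF, −78 °C; aq. NH4Cl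
Reagents that add atoms: methylmagnesium bromide, C[Mg]Br
Why: Grignard addition to an α,α-dialkoxy ester: the magnesium hemiketal is stabilised by the two α-methoxy groups and the quaternary neighbour and collapses only on work-up, so the reaction stops at the methyl ketone, as in the usual preparation of α-keto acetals.

Step 3
Reactants: 4 3,3-dimethoxyhex-5-en-2-one
Product: 5 3,3-dimethoxy-4-oxopentanal
Conditions: O3, CH2Cl2, −78 °C; then PPh3, −78 °C to rt; used crude
Reagents that add atoms: ozone, [O-][O+]=O
Why: Ozonolysis with reductive work-up cleaves the only C=C bond; the ketone and the α-keto ketal are untouched, and the neutral phosphine work-up avoids β-elimination of methanol from the aldehyde, which is used at once.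

Step 4
Reactants: 6 but-3-en-2-one; 7 (Z)-but-2-ene-1,4-diyl diacetate
Product: 8 (E)-4-oxopent-2-en-1-yl acetate
Conditions: second-generation Grubbs catalyst RuCl2(=CHPh)(PCy3)(H2IMes) (2 mol %), excess 6, CH2Cl2, 40 °C
Reagents that add atoms: none
Why: Olefin cross-metathesis of an electron-poor enone with an electron-rich symmetrical internal alkene is a well-matched pairing and gives the E enone as the thermodynamic product.

Step 5
Reactants: 8 (E)-4-oxopent-2-en-1-yl acetate
Product: 9 (E)-4-[(tert-butyldimethylsilyl)oxy]penta-2,4-dien-1-yl acetate
Conditions: TBSOTf, Et3N, CH2Cl2, 0 °C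
Reagents that add atoms: tert-butyldimethylsilyl trifluoromethanesulfonate, CC(C)(C)[Si](C)(C)OS(=O)(=O)C(F)(F)F
Why: Soft enolisation of a methyl enone with a silyl triflate and a tertiary amine removes a methyl proton and gives the cross-conjugated 2-silyloxy-1,3-diene; the E alkene is not touched and the acetate is not enolised.

Step 6
Reactants: 10 1,1,3,3-tetramethoxypropane
Product: 11 sodium (E)-3-oxoprop-1-en-1-olate (sodium malondialdehyde)
Conditions: 1 M aq. HCl (1 equiv), 40 °C; then aq. NaOH (2 equiv), 0 °C; evaporation, trituration with acetone
Reagents that add atoms: water, O; sodium hydroxide, [Na+].[OH-]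
Why: Acid hydrolysis of the bis-acetal and neutralisation give the stable, weighable sodium enolate, the usual storage form of malondialdehyde.

Step 7
Reactants: 5 3,3-dimethoxy-4-oxopentanal; 11 sodium malondialdehyde; 9 (E)-4-[(tert-butyldimethylsilyl)oxy]penta-2,4-dien-1-yl acetate
Product: 14 (E)-3-[4-(2,2-dimethoxy-3-oxobutyl)-5-formyl-4H-pyran-2-yl]prop-2-en-1-yl acetate (racemic at pyran C4 = C4a), via alkylidene malondialdehyde 12 (not isolated), via silyl ketal cycloadduct 13 (not isolated)
Conditions: 11, CF3CO2H (1.0 equiv), CH2Cl2, 0 °C; then 5, 9 (1.5 equiv), ethylenediammonium diacetate (10 mol %), 4 Å molecular sieves, 0 °C to rt; then pyridinium p-toluenesulfonate (0.3 equiv), 40 °C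
Reagents that add atoms: none
Why: Domino Knoevenagel condensation and inverse-electron-demand hetero-Diels–Alder reaction of a 1,3-dicarbonyl compound with a silyl enol ether as the 2π partner (stepwise equivalent: Mukaiyama–Michael addition and O-closure): freed malondialdehyde condenses with 5 to the 1-oxadiene 12, the CH2 terminus of 9 bonds to C4a and the aldehyde oxygen to C3 to give 13, and mild acid expels the silanol into conjugation with the side-chain alkene. C4a forms racemic, which does not matter because it is flattened in step 9, and the α-keto ketal resists the anhydrous acid.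

Step 8
Reactants: 14 (E)-3-[4-(2,2-dimethoxy-3-oxobutyl)-5-formyl-4H-pyran-2-yl]prop-2-en-1-yl acetate
Product: 15 (E)-3-[(7R)-7-hydroxy-6,6-dimethoxy-7-methyl-8-oxo-5,6,7,8-tetrahydro-4aH-isochromen-3-yl]prop-2-en-1-yl acetate (both C4a epimers)
Conditions: (5aS,10bR)-2-(pentafluorophenyl)-5a,10b-dihydro-4H,6H-indeno[2,1-b][1,2,4]triazolo[4,3-d][1,4]oxazin-2-ium tetrafluoroborate (15 mol %), Et3N (15 mol %), toluene, rt
Reagents that add atoms: none
Why: Et3N deprotonates the triazolium salt, the carbene adds to the C8 formyl group, proton transfer gives the hydroxy-enamine, its C8 attacks the C7 ketone, and proton transfer with loss of the carbene leaves the tertiary ketol. This is the intramolecular crossed aldehyde–ketone benzoin reaction, known with aminoindanol-derived triazolium salts to give cyclic tertiary α-ketols. Ring B closes in the 6-exo-trig mode, C8 adding to the exocyclic C7=O across C8a, C4a, C5 and C6. The C7 centre is set by the catalyst, whose indane wall shields one face of the hydroxy-enamine; C4a bears only hydrogen and C6 carries two identical methoxy groups, so the substrate bias should be small and both C4a epimers should follow the catalyst to 7R. The step needs acyl-anion rather than homoenolate reactivity and attack on one ketone only: the vinylogous formyl group, like an electron-rich aryl aldehyde, is a good donor but a poor acceptor, which suppresses dimerisation; attack through C1 would need a bridged ring; the α,α-dimethoxy ketone is activated, cannot enolise towards C6 and is the only ketone present. The N-pentafluorophenyl carbene with a weak amine base is the combination that favours acyl-anion chemistry, and the sp3 C4a prevents aromatisation of the product.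

Step 9
Reactants: 15 (E)-3-[(7R)-7-hydroxy-6,6-dimethoxy-7-methyl-8-oxo-5,6,7,8-tetrahydro-4aH-isochromen-3-yl]prop-2-en-1-yl acetate
Product: 18 (E)-3-[(7S)-7-hydroxy-7-methyl-6,8-dioxo-7,8-dihydro-6H-isochromen-3-yl]prop-2-en-1-yl acetate, via pyrylium tetrafluoroborate 16 (not isolated), via azaphilone dimethyl ketal 17 (not isolated)
Conditions: Ph3CBF4 (1.2 equiv), 2,6-di-tert-butyl-4-methylpyridine (1.5 equiv), CH2Cl2, 0 °C to rt; then THF, 0.5 M aq. HCl, 0 °C
Reagents that add atoms: water, O
Why: Trityl cation abstracts hydride from the doubly allylic C4a–H of the 4-substituted 4H-pyran (the known pyran-to-pyrylium oxidation), the hindered pyridine removes the acidic C5 proton to give the 4-alkylidenepyran 17, and there the ketal is a vinylogous orthoester that ionises with the help of O2 and is hydrolysed by dilute acid. C7 is not touched; its descriptor changes from R to S only because C6 changes from ketal to ketone.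

Step 10
Reactants: 19 orsellinic acid (2,4-dihydroxy-6-methylbenzoic acid)
Product: 20 tert-butyldimethylsilyl 2,4-bis[(tert-butyldimethylsilyl)oxy]-6-methylbenzoate
Conditions: TBSCl (3.5 equiv), imidazole (7 equiv), DMF, rt
Reagents that add atoms: tert-butyldimethylsilyl chloride, CC(C)(C)[Si](C)(C)Cl
Why: Exhaustive silylation of the acid and both phenols; the silyl ester is the handle for the next step.

Step 11
Reactants: 20 tert-butyldimethylsilyl 2,4-bis[(tert-butyldimethylsilyl)oxy]-6-methylbenzoate
Product: 21 2,4-bis[(tert-butyldimethylsilyl)oxy]-6-methylbenzoyl chloride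
Conditions: (COCl)2 (1.2 equiv), DMF (cat.), CH2Cl2, 0 °C to rt; used crude
Reagents that add atoms: oxalyl chloride, O=C(Cl)C(=O)Cl
Why: Silyl esters are converted by oxalyl chloride and catalytic DMF into acid chlorides with release of the silyl chloride instead of HCl, so the two aryl silyl ethers survive.

Step 12
Reactants: 18 (E)-3-[(7S)-7-hydroxy-7-methyl-6,8-dioxo-7,8-dihydro-6H-isochromen-3-yl]prop-2-en-1-yl acetate; 21 2,4-bis[(tert-butyldimethylsilyl)oxy]-6-methylbenzoyl chloride
Product: 22 (7S)-3-[(E)-3-acetoxyprop-1-en-1-yl]-7-methyl-6,8-dioxo-7,8-dihydro-6H-isochromen-7-yl 2,4-bis[(tert-butyldimethylsilyl)oxy]-6-methylbenzoate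
Conditions: 21 (2 equiv), Et3N (3 equiv), DMAP (1 equiv), CH2Cl2, 0 °C to rt
Reagents that add atoms: none
Why: Acylation of a tertiary alcohol by an acid chloride under nucleophilic catalysis (acylpyridinium); in 18 the carbinol carbon is flanked by two sp2 carbonyl carbons, and acylation of the C7 hydroxyl of azaphilones is a known operation. The C7–O bond is not broken, so the configuration is retained.

Step 13
Reactants: 22 (7S)-3-[(E)-3-acetoxyprop-1-en-1-yl]-7-methyl-6,8-dioxo-7,8-dihydro-6H-isochromen-7-yl 2,4-bis[(tert-butyldimethylsilyl)oxy]-6-methylbenzoate
Product: 23 (7S)-3-[(E)-3-acetoxyprop-1-en-1-yl]-7-methyl-6,8-dioxo-7,8-dihydro-6H-isochromen-7-yl 2,4-dihydroxy-6-methylbenzoate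
Conditions: Bu4NF (2.2 equiv), AcOH (2.5 equiv), THF, 0 °C
Reagents that add atoms: none
Why: Fluoride cleaves aryl silyl ethers rapidly at 0 °C, and buffered with acetic acid it is neither basic nor nucleophilic enough to attack the allylic acetate, the tertiary ester or C1 of the azaphilone.

## Compound list

1 | methyl 2,2-dimethoxyacetate | COC(OC)C(=O)OC | starting material
2 | allyl bromide | C=CCBr | starting material
3 | methyl 2,2-dimethoxypent-4-enoate | C=CCC(OC)(OC)C(=O)OC | intermediate
4 | 3,3-dimethoxyhex-5-en-2-one | C=CCC(OC)(OC)C(C)=O | intermediate
5 | 3,3-dimethoxy-4-oxopentanal | CC(=O)C(OC)(OC)CC=O | intermediate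
6 | but-3-en-2-one | C=CC(C)=O | starting material
7 | (Z)-but-2-ene-1,4-diyl diacetate | CC(=O)OC/C=C\COC(C)=O | starting material
8 | (E)-4-oxopent-2-en-1-yl acetate | CC(=O)/C=C/COC(C)=O | intermediate
9 | (E)-4-[(tert-butyldimethylsilyl)oxy]penta-2,4-dien-1-yl acetate | C=C(O[Si](C)(C)C(C)(C)C)/C=C/COC(C)=O | intermediate
10 | 1,1,3,3-tetramethoxypropane | COC(CC(OC)OC)OC | starting material
11 | sodium (E)-3-oxoprop-1-en-1-olate (sodium malondialdehyde) | [Na+].[O-]/C=C/C=O | intermediate
12 | 2-(3,3-dimethoxy-4-oxopentylidene)propanedial | CC(=O)C(OC)(OC)CC=C(C=O)C=O | intermediate (not isolated)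
13 | (E)-3-[2-[(tert-butyldimethylsilyl)oxy]-4-(2,2-dimethoxy-3-oxobutyl)-5-formyl-3,4-dihydro-2H-pyran-2-yl]prop-2-en-1-yl acetate, mixture of diastereomers | CC(=O)OC/C=C/C1(O[Si](C)(C)C(C)(C)C)CC(CC(OC)(OC)C(C)=O)C(C=O)=CO1 | intermediate (not isolated)
14 | (E)-3-[4-(2,2-dimethoxy-3-oxobutyl)-5-formyl-4H-pyran-2-yl]prop-2-en-1-yl acetate, racemic | CC(=O)OC/C=C/C1=CC(CC(OC)(OC)C(C)=O)C(C=O)=CO1 | intermediate
15 | (E)-3-[(7R)-7-hydroxy-6,6-dimethoxy-7-methyl-8-oxo-5,6,7,8-tetrahydro-4aH-isochromen-3-yl]prop-2-en-1-yl acetate, both C4a epimers | CC(=O)OC/C=C/C1=CC2CC(OC)(OC)[C@](C)(O)C(=O)C2=CO1 | intermediate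
16 | (7R)-3-[(E)-3-acetoxyprop-1-en-1-yl]-7-hydroxy-6,6-dimethoxy-7-methyl-8-oxo-5,6,7,8-tetrahydroisochromenylium tetrafluoroborate | CC(=O)OC/C=C/c1cc2CC(OC)(OC)[C@](C)(O)C(=O)c2c[o+]1.F[B-](F)(F)F | intermediate (not isolated)
17 | (E)-3-[(7R)-7-hydroxy-6,6-dimethoxy-7-methyl-8-oxo-7,8-dihydro-6H-isochromen-3-yl]prop-2-en-1-yl acetate | CC(=O)OC/C=C/C1=CC2=CC(OC)(OC)[C@](C)(O)C(=O)C2=CO1 | intermediate (not isolated)
18 | (E)-3-[(7S)-7-hydroxy-7-methyl-6,8-dioxo-7,8-dihydro-6H-isochromen-3-yl]prop-2-en-1-yl acetate | CC(=O)OC/C=C/C1=CC2=CC(=O)[C@](C)(O)C(=O)C2=CO1 | intermediate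
19 | orsellinic acid (2,4-dihydroxy-6-methylbenzoic acid) | Cc1cc(O)cc(O)c1C(=O)O | starting material
20 | tert-butyldimethylsilyl 2,4-bis[(tert-butyldimethylsilyl)oxy]-6-methylbenzoate | Cc1cc(O[Si](C)(C)C(C)(C)C)cc(O[Si](C)(C)C(C)(C)C)c1C(=O)O[Si](C)(C)C(C)(C)C | intermediate
21 | 2,4-bis[(tert-butyldimethylsilyl)oxy]-6-methylbenzoyl chloride | Cc1cc(O[Si](C)(C)C(C)(C)C)cc(O[Si](C)(C)C(C)(C)C)c1C(=O)Cl | intermediate
22 | (7S)-3-[(E)-3-acetoxyprop-1-en-1-yl]-7-methyl-6,8-dioxo-7,8-dihydro-6H-isochromen-7-yl 2,4-bis[(tert-butyldimethylsilyl)oxy]-6-methylbenzoate | CC(=O)OC/C=C/C1=CC2=CC(=O)[C@](C)(OC(=O)c3c(C)cc(O[Si](C)(C)C(C)(C)C)cc3O[Si](C)(C)C(C)(C)C)C(=O)C2=CO1 | intermediate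
23 | (7S)-3-[(E)-3-acetoxyprop-1-en-1-yl]-7-methyl-6,8-dioxo-7,8-dihydro-6H-isochromen-7-yl 2,4-dihydroxy-6-methylbenzoate | CC(=O)OC/C=C/C1=CC2=CC(=O)[C@](C)(OC(=O)c3c(C)cc(O)cc3O)C(=O)C2=CO1 | target

## Step count and least certain steps

Total: 13 steps. Longest linear sequence: 8 steps (1, 2, 3, 7, 8, 9, 12, 13).

**Step 8 (key step).**
- What may go wrong: loss of catalyst control for the mismatched C4a antipode of racemic 14, as slow turnover or the opposite facial preference, which would appear as reduced enantiomeric purity once C4a is flattened. A second possibility is protonation of the hydroxy-enamine at C1 followed by β-loss of the ring oxygen, which opens ring A.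
- Fallback: give up catalyst control and resolve. The route is left at 14, which is cyclised with an achiral carbene (3-benzyl-5-(2-hydroxyethyl)-4-methylthiazolium chloride, Et3N, EtOH, 60 °C) to the ketol racemic at C7, F1. Under the conditions of step 9, F1 passes through the racemic pyrylium salt F2 and the racemic dimethyl ketal F3 to the racemic azaphilone alcohol F4. F4 has a single stereocentre and is separated by preparative chromatography on a chiral stationary phase; the S enantiomer rejoins the route at 18.

**Step 7.**
- What may go wrong: 9 may engage 12 through its diene terminus (carbocyclic Diels–Alder reaction) or be hydrolysed by the water of condensation. 12 may be consumed by a second malondialdehyde, or lose methanol from the β-ketal.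
- Fallback: use an enol ether that is not a diene and unveil the alkene afterwards. The route is left at 8. Conjugate addition of PhSeH (from (PhSe)2 and NaBH4, EtOH, then AcOH) gives 4-oxo-2-(phenylselanyl)pentyl acetate F5. Kinetic enolisation (LiN(SiMe3)2, THF, −78 °C, then TBSOTf) gives 4-[(tert-butyldimethylsilyl)oxy]-2-(phenylselanyl)pent-4-en-1-yl acetate F6. F6 replaces 9 in the union with 5 and 11 and gives, through 12 and the silyl ketal F7, the selanyl 4H-pyran F8. Oxidation (H2O2, pyridine, CH2Cl2, 0 °C) to the selenoxide F9 and syn-elimination at rt, which runs away from the acetoxy-bearing carbon and into conjugation, restore the E alkene and return to the route at 14.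

**Step 9.**
- What may go wrong: slow hydride transfer, because the acyl group on C8a makes the pyran a poorer hydride donor than a simple 4H-pyran, with competing ionisation of the allylic acetate or attack of the cation on the dienol ether.
- Fallback: enolate-based dehydrogenation in place of hydride abstraction. The route is left at 15. The ketal is hydrolysed with forcing acid (CF3CO2H–H2O, CH2Cl2, 0 °C to rt) to the 4a,5-dihydro dione F10. Me3SiOTf and Et3N give the bis-silyl compound F11, the C5=C6 silyl enol ether with a silylated C7 hydroxyl; C5 is the only enolisable position. Saegusa–Ito oxidation (Pd(OAc)2, MeCN, rt) gives the 7-O-trimethylsilyl azaphilone F12, and dilute acid removes the silyl ether to return at 18.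

**Step 12.**
- What may go wrong: slow acyl transfer from the doubly ortho-substituted acylpyridinium ion to the tertiary hydroxyl, with base-induced decomposition of 18 over the long reaction time.
- Fallback: build the arene after the ester bond. The route is left at 18, which is heated with 2,2-dimethyl-6-(2,4-dioxopentyl)-4H-1,3-dioxin-4-one in toluene at 100 °C. Retro-[4+2] loss of acetone gives the acylketene F13, a sterically undemanding acylating agent that is trapped by the tertiary hydroxyl to give the triketo ester F14. Intramolecular aldol condensation and dehydration (Cs2CO3, iPrOH, 0 °C, then AcOH) form the orsellinate ring and return directly at 23, without 22 and step 13.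

## Further compounds

F1 | step 8 | (E)-3-[7-hydroxy-6,6-dimethoxy-7-methyl-8-oxo-5,6,7,8-tetrahydro-4aH-isochromen-3-yl]prop-2-en-1-yl acetate, racemic at C7, both C4a epimers | CC(=O)OC/C=C/C1=CC2CC(OC)(OC)C(C)(O)C(=O)C2=CO1
F2 | step 8 | 3-[(E)-3-acetoxyprop-1-en-1-yl]-7-hydroxy-6,6-dimethoxy-7-methyl-8-oxo-5,6,7,8-tetrahydroisochromenylium tetrafluoroborate, racemic | CC(=O)OC/C=C/c1cc2CC(OC)(OC)C(C)(O)C(=O)c2c[o+]1.F[B-](F)(F)F
F3 | step 8 | (E)-3-[7-hydroxy-6,6-dimethoxy-7-methyl-8-oxo-7,8-dihydro-6H-isochromen-3-yl]prop-2-en-1-yl acetate, racemic | CC(=O)OC/C=C/C1=CC2=CC(OC)(OC)C(C)(O)C(=O)C2=CO1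
F4 | step 8 | (E)-3-[7-hydroxy-7-methyl-6,8-dioxo-7,8-dihydro-6H-isochromen-3-yl]prop-2-en-1-yl acetate, racemic | CC(=O)OC/C=C/C1=CC2=CC(=O)C(C)(O)C(=O)C2=CO1
F5 | step 7 | 4-oxo-2-(phenylselanyl)pentyl acetate, racemic | CC(=O)CC([Se]c1ccccc1)COC(C)=O
F6 | step 7 | 4-[(tert-butyldimethylsilyl)oxy]-2-(phenylselanyl)pent-4-en-1-yl acetate, racemic | C=C(O[Si](C)(C)C(C)(C)C)CC([Se]c1ccccc1)COC(C)=O
F7 | step 7 | 3-[2-[(tert-butyldimethylsilyl)oxy]-4-(2,2-dimethoxy-3-oxobutyl)-5-formyl-3,4-dihydro-2H-pyran-2-yl]-2-(phenylselanyl)propyl acetate, mixture of diastereomers | CC(=O)OCC([Se]c1ccccc1)CC1(O[Si](C)(C)C(C)(C)C)CC(CC(OC)(OC)C(C)=O)C(C=O)=CO1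
F8 | step 7 | 3-[4-(2,2-dimethoxy-3-oxobutyl)-5-formyl-4H-pyran-2-yl]-2-(phenylselanyl)propyl acetate, mixture of diastereomers | CC(=O)OCC([Se]c1ccccc1)CC1=CC(CC(OC)(OC)C(C)=O)C(C=O)=CO1
F9 | step 7 | 3-[4-(2,2-dimethoxy-3-oxobutyl)-5-formyl-4H-pyran-2-yl]-2-(phenylseleninyl)propyl acetate, mixture of diastereomers | CC(=O)OCC([Se](=O)c1ccccc1)CC1=CC(CC(OC)(OC)C(C)=O)C(C=O)=CO1
F10 | step 9 | (E)-3-[(7S)-7-hydroxy-7-methyl-6,8-dioxo-5,6,7,8-tetrahydro-4aH-isochromen-3-yl]prop-2-en-1-yl acetate, both C4a epimers | CC(=O)OC/C=C/C1=CC2CC(=O)[C@](C)(O)C(=O)C2=CO1
F11 | step 9 | (E)-3-[(7S)-7-methyl-8-oxo-6,7-bis[(trimethylsilyl)oxy]-7,8-dihydro-4aH-isochromen-3-yl]prop-2-en-1-yl acetate, both C4a epimers | CC(=O)OC/C=C/C1=CC2C=C(O[Si](C)(C)C)[C@](C)(O[Si](C)(C)C)C(=O)C2=CO1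
F12 | step 9 | (E)-3-[(7S)-7-methyl-6,8-dioxo-7-[(trimethylsilyl)oxy]-7,8-dihydro-6H-isochromen-3-yl]prop-2-en-1-yl acetate | CC(=O)OC/C=C/C1=CC2=CC(=O)[C@](C)(O[Si](C)(C)C)C(=O)C2=CO1
F13 | step 12 | 3,5,7-trioxooct-1-en-1-one (acylketene) | CC(=O)CC(=O)CC(=O)C=C=O
F14 | step 12 | (7S)-3-[(E)-3-acetoxyprop-1-en-1-yl]-7-methyl-6,8-dioxo-7,8-dihydro-6H-isochromen-7-yl 3,5,7-trioxooctanoate | CC(=O)OC/C=C/C1=CC2=CC(=O)[C@](C)(OC(=O)CC(=O)CC(=O)CC(C)=O)C(=O)C2=CO1
A1 | alternative 1 | tert-butyl 2,4-dihydroxy-3-methyl-6-[(E)-2-oxo-5-[(tert-butyldimethylsilyl)oxy]pent-3-en-1-yl]benzoate | CC(C)(C)OC(=O)c1c(O)c(C)c(O)cc1CC(=O)/C=C/CO[Si](C)(C)C(C)(C)C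
A2 | alternative 1 | tert-butyl 2-[3-methyl-4-oxo-6-[(E)-2-oxo-5-[(tert-butyldimethylsilyl)oxy]pent-3-en-1-yl]-4H-pyran-2-yl]acetate | CC(C)(C)OC(=O)CC1=C(C)C(=O)C=C(CC(=O)/C=C/CO[Si](C)(C)C(C)(C)C)O1
A3 | alternative 2 | 2,4-bis(methoxymethoxy)-3-methyl-6-[(E)-5-acetoxy-2-oxopent-3-en-1-yl]benzaldehyde | CC(=O)OC/C=C/C(=O)Cc1cc(OCOC)c(C)c(OCOC)c1C=O
A4 | alternative 2 | 3,5-bis(methoxymethoxy)-4-methylbenzyne | COCOC1=C(C)C(OCOC)=CC#C1
A5 | alternative 2 | (E)-4,6-dioxohex-2-en-1-yl acetate | CC(=O)OC/C=C/C(=O)CC=O
A6 | alternative 3 | (7S)-3-[(E)-3-acetoxyprop-1-en-1-yl]-7-methyl-6,8-dioxo-7,8-dihydro-6H-isochromen-7-yl 2,4-bis[(tert-butyldimethylsilyl)oxy]-6-methylbenzoate (identical with 22) | CC(=O)OC/C=C/C1=CC2=CC(=O)[C@](C)(OC(=O)c3c(C)cc(O[Si](C)(C)C(C)(C)C)cc3O[Si](C)(C)C(C)(C)C)C(=O)C2=CO1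
A7 | alternative 3 | (E)-3-(4-methylidene-4H-pyran-2-yl)prop-2-en-1-yl acetate | CC(=O)OC/C=C/C1=CC(=C)C=CO1
A8 | alternative 3 | tert-butyl (2R)-2-[[2,4-bis[(tert-butyldimethylsilyl)oxy]-6-methylbenzoyl]oxy]-3-chloro-2-methyl-3-oxopropanoate | O=C(Cl)[C@](C)(OC(=O)c1c(C)cc(O[Si](C)(C)C(C)(C)C)cc1O[Si](C)(C)C(C)(C)C)C(=O)OC(C)(C)C
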